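A leftover of incoming ligand is what you watch here. The north-east run, with 1.63 of it per starting complex, reads highest at 47% at 2.50 h and falls to 37% at 10.0 h. The west run, with 0.733, is still creeping up to 37% at 15.0 h.

in all of them: starting complex 0.30 M
- west: incoming ligand 0.22 M; leaving ligand 0.60 M (fed, over 4.0 h); temperature 0 °C; run made earlier; the fed solution adds 0.50 times the starting volume
- north-east: incoming ligand 0.49 M; leaving ligand 0.60 M (fed, over 4.0 h); temperature 15 °C; run made earlier; the fed solution adds 0.50 times the starting volume
- maple: incoming ligand 0.330 M; leaving ligand 0.600 M (fed, over 4.0 h); at 5 °C until 4.0 h, from then on at 25 °C; the fed solution adds 0.50 times the starting volume; time 25 h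
- cedar: incoming ligand 0.330 M; leaving ligand 0.600 M (fed, over 4.0 h); at 5 °C throughout; the fed solution adds 0.50 times the starting volume; time 80 h

| run | time / h | complex with one exchanged / % |
|---|---|---|
| west | 3.00 | 24 |
| west | 6.00 | 32 |
| west | 10.0 | 34 |
| west | 12.0 | 36 |
| west | 15.0 | 37 |
| north-east | 0.833 | 42 |
| north-east | 1.50 | 45 |
| north-east | 2.50 | 47 |
| north-east | 5.00 | 43 |
| north-east | 10.0 | 37 |

(scatter of a reading: 1.5 percentage points)

- the winner by amount of complex with one exchanged, in percent of the starting complex charged; "neither" if no more than 2 percentage points parts them (maple / cedar / neither)
- how much complex with one exchanged is there at the end, in percent of the starting complex charged: maple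
- how much complex with one exchanged is there at the end, in percent of the starting complex charged: cedar

- amounts are per litre of the starting volume; all of the dose is in the solution fed

Maple and cedar each hold 1.10 of incoming ligand per starting complex. That fraction is the exchange budget: the exchanges the flask can pay for per starting complex. I take it that a complex can take two exchanges, which makes incoming ligand the limiting reagent. I assume both exchanges are first order in incoming ligand, so that concentration cancels from their ratio, and at a fixed temperature the amount of complex with one exchanged follows the budget used, not the clock.

Where does this budget land? West and north-east both read 37% when last read, west still rising and north-east falling, so I put the best budget between theirs: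

midpoint of the budgets = (0.733 + 1.63) / 2 = 1.18

Maple and cedar sit 0.0833 below that, so my first estimate for them is about 47%, the highest north-east reading, give or take 1.5 percentage points.

But west was still rising when last read, so it may not have used its budget, and that midpoint is rough. The budget of maple and cedar still lies between the two runs, so I keep the estimate.

Is there time to use the budget? Cedar runs 5.33 times as long as the last west reading, and at 5 °C against 0 °C. I take it as used. Maple gets 25 h, at 25 °C from 4.0 h on, which is the weak point: I have no reading at 25 °C to show how warming shifts the two exchanges. So I put maple no higher and call it neither.

The forecast differs: cedar, maple 20%, cedar 27%, in its own words “with maple further along”.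

The flasks give maple 42.9% and cedar 47.1%, so cedar wins.

    starting complex + incoming ligand → leaving ligand + complex with one exchanged (k = 0.899 M⁻¹ h⁻¹, Ea = 67.0 kJ mol⁻¹)
    complex with one exchanged + incoming ligand → leaving ligand + complex with two exchanged (k = 0.470 M⁻¹ h⁻¹, Ea = 73.0 kJ mol⁻¹)
    starting complex + complex with one exchanged → side product (k = 0.00766 M⁻¹ h⁻¹, Ea = 73.0 kJ mol⁻¹)
    (constants at 5 °C)

At the end, incoming ligand stands at 0% of its charge in maple and 0.067% in cedar. Count the exchanges in cedar, taking side product at half its percentage, as it holds two complexes and one exchange:

47.1% + 2 × 30.7% + 2.82% / 2 = 1.10 of a budget of 1.10

A neighbour of cedar, charged with 0.56 M of incoming ligand, has a budget of 1.87, and it ends with 17.4% of complex with one exchanged and 80.8% of complex with two exchanged.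

(The earlier runs and the new flask were generated by integration for an exercise; scatter was added.)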